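**Plan**
- **Enabling feature:** in ring C (O1–C2H2–C3–C4–C4a–C8a) the tertiary carbinol C3, which carries ring B, is bonded directly to the C4 aryl ketone on ring A. This α-ketol is what an aldehyde carbon (C4) and a ketone carbon (C3) give in a crossed benzoin reaction.
- **Cuts, in retrosynthetic order:** the three phenol protecting groups; C3–C4, which opens ring C to a keto aldehyde; O1–C2, which gives a ring A salicylaldehyde and a ring B chloromethyl ketone; C2–C3, which gives a chloromethyl anion and a ring B aldehyde; and the two aryl–prenyl bonds.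
- **Forward order:** rings A and B are bought as 2,4,6-trihydroxybenzaldehyde and 4-hydroxy-2-methoxybenzaldehyde. The C6 prenyl group comes from an O-prenyl ether by a Claisen–Cope shift, and the C3' prenyl group from a directed lithiation. The halves are joined as an aryl ether, and ring C, the only ring made, closes last.
- **Stereochemistry:** the single stereocentre C3 (R) is created in the ring closure under control of an enantiopure aminoindanol-derived triazolylidene. C3 is fully substituted, so the final deprotection cannot epimerise it.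

Key step: step 9

Assumption: the facial preference of the aminoindanol-derived carbene is inferred by analogy with simpler 2-(2-aryl-2-oxoethoxy)benzaldehydes. The (5aR,10bS) salt is written for (R)-17. Should a configuration check (ECD or X-ray) show the mirror image, the equally available (5aS,10bR) salt takes its place without other change.

**Step 1**
Reactants: 1 2,4,6-trihydroxybenzaldehyde
Product: 2 2-hydroxy-4,6-bis(methoxymethoxy)benzaldehyde
Conditions: MOMCl (2.2 equiv), i-Pr2NEt, CH2Cl2, 0 °C → rt
Reagents that add atoms: chloromethyl methyl ether (MOMCl), COCCl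
Why: Base-mediated O-alkylation of phenols with an α-chloro ether (acetal-type Williamson reaction): the para hydroxyl and one ortho hydroxyl react, after which the last ortho hydroxyl is locked in a strong hydrogen bond to the formyl oxygen and stays free at this stoichiometry.

**Step 2**
Reactants: 2 2-hydroxy-4,6-bis(methoxymethoxy)benzaldehyde; 3 prenyl bromide (1-bromo-3-methylbut-2-ene)
Product: 4 2,4-bis(methoxymethoxy)-6-[(3-methylbut-2-en-1-yl)oxy]benzaldehyde
Conditions: K2CO3, DMF, rt
Reagents that add atoms: none
Why: Williamson ether synthesis: carbonate in a dipolar aprotic solvent frees the chelated phenoxide, which displaces the primary allylic bromide at oxygen by SN2, while the acetal ethers and the aldehyde are inert to the mild base.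

**Step 3**
Reactants: 4 2,4-bis(methoxymethoxy)-6-[(3-methylbut-2-en-1-yl)oxy]benzaldehyde
Product: 7 6-hydroxy-2,4-bis(methoxymethoxy)-3-(3-methylbut-2-en-1-yl)benzaldehyde, via ortho-dienone 5 (not isolated), via para-dienone 6 (not isolated)
Conditions: PhNEt2, 200 °C, argon, sealed tube
Reagents that add atoms: none
Why: Tandem aromatic Claisen–Cope (para-Claisen) rearrangement: the first [3,3] shift puts a 1,1-dimethylallyl group on the only free ortho carbon, the crowded dienone 5 relays it by a second [3,3] shift to the para carbon between the two acetal ethers, and tautomerisation of 6 restores the chelated phenol, a course well known for the analogous 2-prenyloxy-4,6-bis(methoxymethoxy)aryl ketones.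

**Step 4**
Reactants: 8 4-hydroxy-2-methoxybenzaldehyde
Product: 9 2-methoxy-4-(methoxymethoxy)benzaldehyde
Conditions: MOMCl, i-Pr2NEt, CH2Cl2, 0 °C → rt
Reagents that add atoms: chloromethyl methyl ether (MOMCl), COCCl
Why: Routine phenol protection by O-alkylation with an α-chloro ether, which also installs the stronger of the two directing groups needed for the lithiation in step 5.

**Step 5**
Reactants: 9 2-methoxy-4-(methoxymethoxy)benzaldehyde; 3 prenyl bromide
Product: 13 2-methoxy-4-(methoxymethoxy)-3-(3-methylbut-2-en-1-yl)benzaldehyde, via lithium amino alkoxide 10 (not isolated), via aryllithium 11 (not isolated), via prenylated amino alkoxide 12 (not isolated)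
Conditions: N-methylpiperazine, n-BuLi, THF, −20 °C; n-BuLi, −20 → 0 °C; 3, −78 °C → rt; H2O
Reagents that add atoms: none
Why: In-situ masking of the aldehyde as a lithium α-amino alkoxide (Comins method) followed by directed ortho-metalation: the piperazine adduct directs only weakly, so the carbon between the methoxy and methoxymethoxy groups, doubly coordinated and most acidic, is lithiated, the aryllithium displaces the allylic bromide by SN2, and water releases the aldehyde.

**Step 6**
Reactants: 13 2-methoxy-4-(methoxymethoxy)-3-(3-methylbut-2-en-1-yl)benzaldehyde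
Product: 14 racemic 2-chloro-1-[2-methoxy-4-(methoxymethoxy)-3-(3-methylbut-2-en-1-yl)phenyl]ethan-1-ol
Conditions: ClCH2I, MeLi·LiBr, THF, −78 °C; AcOH, −78 °C
Reagents that add atoms: chloroiodomethane, ClCI
Why: Addition of a lithium carbenoid to an aldehyde: iodine–lithium exchange on ClCH2I outruns attack of MeLi on the carbonyl, the chloromethyllithium is trapped as it forms (Barbier mode), and the cold acidic quench keeps the alkoxide from closing to the epoxide; the new carbinol centre is racemic and is erased in step 7.

**Step 7**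
Reactants: 14 racemic 2-chloro-1-[2-methoxy-4-(methoxymethoxy)-3-(3-methylbut-2-en-1-yl)phenyl]ethan-1-ol
Product: 15 2-chloro-1-[2-methoxy-4-(methoxymethoxy)-3-(3-methylbut-2-en-1-yl)phenyl]ethan-1-one
Conditions: Dess–Martin periodinane, CH2Cl2, 0 °C → rt
Reagents that add atoms: none
Why: Dess–Martin oxidation of a secondary benzylic alcohol under near-neutral conditions, which leave the trisubstituted alkene, the acetal ether and the C–Cl bond untouched.

**Step 8**
Reactants: 7 6-hydroxy-2,4-bis(methoxymethoxy)-3-(3-methylbut-2-en-1-yl)benzaldehyde; 15 2-chloro-1-[2-methoxy-4-(methoxymethoxy)-3-(3-methylbut-2-en-1-yl)phenyl]ethan-1-one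
Product: 16 2,4-bis(methoxymethoxy)-6-{2-[2-methoxy-4-(methoxymethoxy)-3-(3-methylbut-2-en-1-yl)phenyl]-2-oxoethoxy}-3-(3-methylbut-2-en-1-yl)benzaldehyde
Conditions: K2CO3, DMF, 0 °C → rt
Reagents that add atoms: none
Why: Williamson ether synthesis on a highly SN2-active α-chloro ketone forms O1–C2, while the weak base, low temperature and prompt work-up hold back aldol condensation of the new keto ether onto the deactivated aldehyde (Rap–Stoermer benzofuran formation).

**Step 9**
Reactants: 16 2,4-bis(methoxymethoxy)-6-{2-[2-methoxy-4-(methoxymethoxy)-3-(3-methylbut-2-en-1-yl)phenyl]-2-oxoethoxy}-3-(3-methylbut-2-en-1-yl)benzaldehyde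
Product: 17 (3R)-3-hydroxy-3-[2-methoxy-4-(methoxymethoxy)-3-(3-methylbut-2-en-1-yl)phenyl]-5,7-bis(methoxymethoxy)-6-(3-methylbut-2-en-1-yl)-2,3-dihydro-4H-chromen-4-one
Conditions: (5aR,10bS)-2-(pentafluorophenyl)-5a,10b-dihydro-4H,6H-indeno[2,1-b][1,2,4]triazolo[4,3-d][1,4]oxazin-2-ium tetrafluoroborate (15 mol %), Et3N (15 mol %), toluene, rt → 40 °C, argon
Reagents that add atoms: none
Why: Et3N deprotonates the triazolium salt, the carbene adds to the ring A formyl group, a proton shift gives the Breslow enaminol (an acyl anion equivalent), its nucleophilic carbon attacks the tethered ring B ketone, and collapse of the adduct expels the carbene and leaves the α-ketol. The closest known reaction type is the enantioselective intramolecular crossed aldehyde–ketone benzoin cyclisation of 2-(2-oxoethoxy)benzaldehydes to 3-hydroxychroman-4-ones with chiral triazolylidenes. Ring C closes in the 6-exo-trig mode through the new C3–C4 bond. C3 is set by the catalyst alone: the indane wall covers one face of the planar enaminol, and the hydrogen bond from the enol O–H to the ketone oxygen together with the short O1–C2 tether fixes which ketone face meets the open side. The step needs chemoselectivity for the cross-coupling, which the substrate secures because only the aldehyde can form the enaminol, its two ortho oxygen substituents and the intramolecular ketone disfavour self-coupling, the α-aryloxy group raises the electrophilicity of the ketone, and a weak amine base in toluene keeps the aldol pathway slow. The small ortho fluorines of the N-aryl group leave room for the hindered aldehyde, and since C3 ends fully substituted no enolisation toward it can erode the configuration.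

**Step 10**
Reactants: 17 (3R)-tris(methoxymethyl) ketol
Product: 18 (3R)-3,5,7-trihydroxy-3-[4-hydroxy-2-methoxy-3-(3-methylbut-2-en-1-yl)phenyl]-6-(3-methylbut-2-en-1-yl)-2,3-dihydro-4H-chromen-4-one (CNP0157505.1)
Conditions: HCl (cat.), MeOH, 40 °C
Reagents that add atoms: none
Why: Acid-catalysed acetal exchange of aryl methoxymethyl ethers with methanol runs at an acidity and temperature below those needed to protonate the trisubstituted alkenes or to ionise the carbinol, whose cation would sit next to a carbonyl group, so C3 keeps its configuration.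

**Compound list**
1 | 2,4,6-trihydroxybenzaldehyde | O=Cc1c(O)cc(O)cc1O | starting material
2 | 2-hydroxy-4,6-bis(methoxymethoxy)benzaldehyde | O=Cc1c(O)cc(OCOC)cc1OCOC | intermediate
3 | prenyl bromide (1-bromo-3-methylbut-2-ene) | CC(C)=CCBr | starting material
4 | 2,4-bis(methoxymethoxy)-6-[(3-methylbut-2-en-1-yl)oxy]benzaldehyde | O=Cc1c(OCC=C(C)C)cc(OCOC)cc1OCOC | intermediate
5 | ortho-dienone: racemic 2,4-bis(methoxymethoxy)-5-(2-methylbut-3-en-2-yl)-6-oxocyclohexa-1,3-diene-1-carbaldehyde (not isolated) | O=CC1=C(OCOC)C=C(OCOC)C(C(C)(C)C=C)C1=O | intermediate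
6 | para-dienone: 2,4-bis(methoxymethoxy)-3-(3-methylbut-2-en-1-yl)-6-oxocyclohexa-1,4-diene-1-carbaldehyde (not isolated) | O=CC1=C(OCOC)C(CC=C(C)C)C(OCOC)=CC1=O | intermediate
7 | 6-hydroxy-2,4-bis(methoxymethoxy)-3-(3-methylbut-2-en-1-yl)benzaldehyde | O=Cc1c(O)cc(OCOC)c(CC=C(C)C)c1OCOC | intermediate
8 | 4-hydroxy-2-methoxybenzaldehyde | COc1cc(O)ccc1C=O | starting material
9 | 2-methoxy-4-(methoxymethoxy)benzaldehyde | COc1cc(OCOC)ccc1C=O | intermediate
10 | lithium [2-methoxy-4-(methoxymethoxy)phenyl](4-methylpiperazin-1-yl)methanolate, racemic (not isolated) | COc1cc(OCOC)ccc1C(O[Li])N1CCN(C)CC1 | intermediate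
11 | 3-lithio derivative of 10, lithium between the methoxy and methoxymethoxy groups (not isolated) | COc1c([Li])c(OCOC)ccc1C(O[Li])N1CCN(C)CC1 | intermediate
12 | lithium [2-methoxy-4-(methoxymethoxy)-3-(3-methylbut-2-en-1-yl)phenyl](4-methylpiperazin-1-yl)methanolate, racemic (not isolated) | COc1c(CC=C(C)C)c(OCOC)ccc1C(O[Li])N1CCN(C)CC1 | intermediate
13 | 2-methoxy-4-(methoxymethoxy)-3-(3-methylbut-2-en-1-yl)benzaldehyde | COc1c(CC=C(C)C)c(OCOC)ccc1C=O | intermediate
14 | racemic 2-chloro-1-[2-methoxy-4-(methoxymethoxy)-3-(3-methylbut-2-en-1-yl)phenyl]ethan-1-ol | COc1c(CC=C(C)C)c(OCOC)ccc1C(O)CCl | intermediate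
15 | 2-chloro-1-[2-methoxy-4-(methoxymethoxy)-3-(3-methylbut-2-en-1-yl)phenyl]ethan-1-one | COc1c(CC=C(C)C)c(OCOC)ccc1C(=O)CCl | intermediate
16 | 2,4-bis(methoxymethoxy)-6-{2-[2-methoxy-4-(methoxymethoxy)-3-(3-methylbut-2-en-1-yl)phenyl]-2-oxoethoxy}-3-(3-methylbut-2-en-1-yl)benzaldehyde | COc1c(C(=O)COc2cc(OCOC)c(CC=C(C)C)c(OCOC)c2C=O)ccc(OCOC)c1CC=C(C)C | intermediate
17 | (3R)-3-hydroxy-3-[2-methoxy-4-(methoxymethoxy)-3-(3-methylbut-2-en-1-yl)phenyl]-5,7-bis(methoxymethoxy)-6-(3-methylbut-2-en-1-yl)-2,3-dihydro-4H-chromen-4-one | COc1c([C@@]2(O)COc3cc(OCOC)c(CC=C(C)C)c(OCOC)c3C2=O)ccc(OCOC)c1CC=C(C)C | intermediate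
18 | (3R)-3,5,7-trihydroxy-3-[4-hydroxy-2-methoxy-3-(3-methylbut-2-en-1-yl)phenyl]-6-(3-methylbut-2-en-1-yl)-2,3-dihydro-4H-chromen-4-one | COc1c([C@@]2(O)COc3cc(O)c(CC=C(C)C)c(O)c3C2=O)ccc(O)c1CC=C(C)C | target

**Total step count:** 10.
**Longest linear sequence:** 7 steps (8 → 9 → 13 → 14 → 15 → 16 → 17 → 18). The ring A branch (1 → 2 → 4 → 7) joins at step 8.

**Steps most likely to fail**

**Step 9.**
- *What may go wrong:* the bulky chiral carbene may add only slowly to the electron-rich, doubly ortho-substituted aldehyde. Face discrimination at the hindered ortho-methoxyaryl ketone may be poor. Base-induced aldol condensation of the tether methylene onto the aldehyde may overtake the benzoin pathway.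
- *Fallback:* it sets out from 16 and returns at 17. The same C3–C4 bond is closed without stereocontrol by the small carbene from 3-ethyl-5-(2-hydroxyethyl)-4-methylthiazolium bromide and Et3N in THF, to give the racemic tris(methoxymethyl) ketol F1. SmI2 in THF–MeOH at −78 °C then removes the α-hydroxy group reductively to give the tris(methoxymethyl) isoflavanone F2. Its potassium enolate (KN(SiMe3)2, THF, −78 °C) is hydroxylated with an enantiopure (8,8-dichlorocamphorylsulfonyl)oxaziridine (Davis oxidation, reagent antipode chosen for R). The stereocentre then comes from a stoichiometric chiral oxidant instead of the catalyst.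

**Step 3.**
- *What may go wrong:* the ortho-dienone may enolise before the second shift, which would strand a 1,1-dimethylallyl group on the wrong carbon. The prenyl ether may undergo a thermal carbonyl-ene cyclisation with the neighbouring aldehyde, or the ether may cleave at 200 °C.
- *Fallback:* it sets out from prenyl bromide 3, with purchased phloroglucinol (Oc1cc(O)cc(O)c1) as the arene, and returns at 7.
  - Two of the three hydroxyls are capped (MOMCl, i-Pr2NEt) to give 3,5-bis(methoxymethoxy)phenol F3.
  - The remaining phenol is silylated (i-Pr3SiCl, imidazole, DMF) to give [3,5-bis(methoxymethoxy)phenoxy]tri(propan-2-yl)silane F4.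
  - n-BuLi in THF at 0 °C lithiates the carbon between the two acetal ethers, since the bulky silyl ether does not direct. Compound 3 then alkylates it to give [3,5-bis(methoxymethoxy)-4-(3-methylbut-2-en-1-yl)phenoxy]tri(propan-2-yl)silane F5.
  - Bu4NF frees 3,5-bis(methoxymethoxy)-4-(3-methylbut-2-en-1-yl)phenol F6.
  - Magnesium-mediated ortho-formylation (MgCl2, Et3N, paraformaldehyde, MeCN, reflux) at either of the two equivalent ortho carbons gives 7.

**Step 10.**
- *What may go wrong:* acid may trigger cyclisation of a prenyl group onto a neighbouring free phenol, addition to the alkenes, or ionisation and dehydration of the tertiary benzylic carbinol.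
- *Fallback:* it sets out from 17 and returns at 18 without any Brønsted acid. Excess Et3SiOTf with 2,2'-bipyridyl in CH2Cl2 at 0 °C → rt exchanges the aryl acetal ethers for silyl ethers and is expected to cap the carbinol as well, to give the (3R)-tetrakis(triethylsilyl) ether F7. Et3N·3HF in THF at 0 °C → rt then strips all four silyl groups.

**Further compounds**
F1 | step 9 | racemic 3-hydroxy-3-[2-methoxy-4-(methoxymethoxy)-3-(3-methylbut-2-en-1-yl)phenyl]-5,7-bis(methoxymethoxy)-6-(3-methylbut-2-en-1-yl)-2,3-dihydro-4H-chromen-4-one | COc1c(C2(O)COc3cc(OCOC)c(CC=C(C)C)c(OCOC)c3C2=O)ccc(OCOC)c1CC=C(C)C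
F2 | step 9 | racemic 3-[2-methoxy-4-(methoxymethoxy)-3-(3-methylbut-2-en-1-yl)phenyl]-5,7-bis(methoxymethoxy)-6-(3-methylbut-2-en-1-yl)-2,3-dihydro-4H-chromen-4-one | COc1c(C2COc3cc(OCOC)c(CC=C(C)C)c(OCOC)c3C2=O)ccc(OCOC)c1CC=C(C)C
F3 | step 3 | 3,5-bis(methoxymethoxy)phenol | Oc1cc(OCOC)cc(OCOC)c1
F4 | step 3 | [3,5-bis(methoxymethoxy)phenoxy]tri(propan-2-yl)silane | CC(C)[Si](Oc1cc(OCOC)cc(OCOC)c1)(C(C)C)C(C)C
F5 | step 3 | [3,5-bis(methoxymethoxy)-4-(3-methylbut-2-en-1-yl)phenoxy]tri(propan-2-yl)silane | CC(C)[Si](Oc1cc(OCOC)c(CC=C(C)C)c(OCOC)c1)(C(C)C)C(C)C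
F6 | step 3 | 3,5-bis(methoxymethoxy)-4-(3-methylbut-2-en-1-yl)phenol | Oc1cc(OCOC)c(CC=C(C)C)c(OCOC)c1
F7 | step 10 | (3R)-3-[2-methoxy-3-(3-methylbut-2-en-1-yl)-4-(triethylsilyloxy)phenyl]-6-(3-methylbut-2-en-1-yl)-3,5,7-tris(triethylsilyloxy)-2,3-dihydro-4H-chromen-4-one | COc1c([C@@]2(O[Si](CC)(CC)CC)COc3cc(O[Si](CC)(CC)CC)c(CC=C(C)C)c(O[Si](CC)(CC)CC)c3C2=O)ccc(O[Si](CC)(CC)CC)c1CC=C(C)C
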